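Start from the amounts: the flask holds 0.014 M of substrate with 1.20 equiv of coupling partner and 1.50 equiv of scavenger, so the substrate is the limiting reagent, and the question is how near its end it comes in 5.0 h.

substrate 0.014 M; coupling partner 1.20 equiv; scavenger 1.50 equiv; time 5.0 h

    substrate + coupling partner ⇌ target + released group (K1 = 2.59, k1 = 0.00896 M⁻¹ s⁻¹)
    coupling partner + released group ⇌ idle adduct, settled at all times (K2 = 91.8 M⁻¹)
    scavenger + released group → scavenged by-product (k3 = 0.0531 M⁻¹ s⁻¹)
    2 substrate → self-condensation product (k4 = 0.101 M⁻¹ s⁻¹)

- percentages count the substrate that a species holds: one self-condensation product counts as two
- released group is meant together with its idle adduct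
- a step written with two of one species runs at k times the square of its concentration and takes two of it each time
- run time (flask): 5.0 h

- part of the substrate that has reacted at 5.0 h
- share of the unused coupling partner that is free and not bound as idle adduct, at 5.0 h

Climb the ladder of times, shortest first. The idle adduct keeps balance with free released group at every moment. At the charged amounts, the first half-life of substrate by self-condensation is 0.0982 h, free released group has a half-life of 0.17 h by scavenging, and substrate has one of 1.3 h by forward coupling alone. Because scavenging is the quicker of the last two, I drop the way back from my reckoning.

Self-condensation starts 18.8 times as fast as coupling, but it fades with the square of c(substrate), so you follow the coupling, pseudo-first-order in substrate, through the tail. Its tail rate, the coupling's rate constant times c(coupling partner) as charged, is 0.542 h⁻¹. Over the run, the tail factor, e to minus tail rate times time, is 0.0666. The fraction left is that factor divided by one plus the starting ratio times the part of the factor gone: 0.359%. So I commit to 99.6% reacted.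

If I take free released group at the end as made as fast as it is scavenged, my estimate of c(released group) is 6.79 × 10⁻⁶ M, and the free share of unused partner comes to 99.9%.

The forecast says 99.5% (99.2% to 99.8%), which stands 0.14 percentage points under mine, and 99.9% (99.7% to >99.9%), holding that the coupling “clears the remaining tail over 5 h”.

The simulation gives 99.5% and 99.9%.

The tail rate times the run time is 2.71 in this flask. The neighbour flask has the same recipe on 0.0035 M of substrate, a quarter of the charge. Both rates scale with that charge, so its starting ratio stays 18.8, but its tail rate falls to 0.135 h⁻¹, and the product to 0.675. The same division leaves 4.98% of the substrate in the neighbour flask. The simulation of that flask shows 5.1% left.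

The constants used here come from no measurement; the run is a simulation.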